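**Retrosynthetic overview**
1. Feature: in the γ-butyrolactone ring O1–C2(=O)–C3–C4–C5, the adjacent stereocentres are C3 (tertiary carbinol with O3 and the vanillyl CH2, C7') and C4 (veratryl CH2, C7). O3 and C7 are cis, and the chain C2–C3–C4–C5 is a masked 2-benzylbut-2-ene-1,4-diol.
2. Lactone ring (second and last ring formed): the O1–C2 acyl bond comes from a C5-hydroxy C2-acid, and the acid comes from the primary C2 carbinol of a C2/C3 diol while O5 stays silylated.
3. C4–C7 bond: invertive SN2 opening of a C3/C4 oxirane by a veratryl Grignard/copper reagent. C3 is quaternary, so only C4 can be attacked.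
4. Oxirane O3–C3–C4 (first ring formed): tartrate-controlled epoxidation of the E allylic alcohol through its free C2–OH fixes C3 and C4 in one operation.
5. C3=C4 alkene: E-selective Wittig reaction of an α-(O-benzylvanillyl) ester ylide with silyloxyacetaldehyde, then DIBAL-H.

Key step: step 6

Remark: the lactone numbering of the target (O1, C2, C3/O3, C4, C5, C7', C7) is used for every intermediate. O-Benzylvanillin is bought rather than made from vanillin.

**Step 1**
Reactants: 1 4-(benzyloxy)-3-methoxybenzaldehyde (O-benzylvanillin)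
Product: 2 [4-(benzyloxy)-3-methoxyphenyl]methanol
Conditions: NaBH4, MeOH, 0 °C
Reagents that add atoms: none
Why: Borohydride 1,2-reduction of an aromatic aldehyde is chemoselective, leaves both aryl ethers untouched and creates no stereocentre.

**Step 2**
Reactants: 2 [4-(benzyloxy)-3-methoxyphenyl]methanol
Product: 3 4-(benzyloxy)-3-methoxybenzyl bromide
Conditions: PBr3, Et2O, 0 °C; used crude
Reagents that add atoms: phosphorus tribromide, BrP(Br)Br
Why: PBr3 bromination (phosphite activation, then SN2 by bromide) is fast at this electron-rich benzylic position at 0 °C, and the solvolysis-prone bromide is carried on at once.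

**Step 3**
Reactants: 3 4-(benzyloxy)-3-methoxybenzyl bromide; 4 ethyl (triphenyl-λ5-phosphanylidene)acetate
Product: 6 ethyl 3-[4-(benzyloxy)-3-methoxyphenyl]-2-(triphenyl-λ5-phosphanylidene)propanoate, via phosphonium bromide 5 (not isolated)
Conditions: toluene, 80 °C; then 1 M NaOH, CH2Cl2, rt
Reagents that add atoms: none
Why: C-Alkylation of a stabilised phosphorane by a benzylic bromide gives the phosphonium salt, whose remaining acidic α-proton is removed by dilute hydroxide faster than the ester is hydrolysed, which should yield the α-substituted stabilised ylide.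

**Step 4**
Reactants: 6 ethyl 3-[4-(benzyloxy)-3-methoxyphenyl]-2-(triphenyl-λ5-phosphanylidene)propanoate; 7 (tert-butyldimethylsilyloxy)acetaldehyde
Product: 8 ethyl (E)-2-[4-(benzyloxy)-3-methoxybenzyl]-4-(tert-butyldimethylsilyloxy)but-2-enoate
Conditions: toluene, 60 °C
Reagents that add atoms: none
Why: A Wittig olefination with an α-branched ester-stabilised ylide in an aprotic solvent favours the oxaphosphetane that puts the ester trans to the aldehyde residue, so the E-enoate (CO2Et trans to CH2OTBS) should dominate and any Z isomer can be removed by chromatography here or after step 5.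

**Step 5**
Reactants: 8 ethyl (E)-2-[4-(benzyloxy)-3-methoxybenzyl]-4-(tert-butyldimethylsilyloxy)but-2-enoate
Product: 9 (E)-2-[4-(benzyloxy)-3-methoxybenzyl]-4-(tert-butyldimethylsilyloxy)but-2-en-1-ol
Conditions: DIBAL-H (2.3 equiv), CH2Cl2, −78 °C; Rochelle salt
Reagents that add atoms: none
Why: DIBAL-H reduces the conjugated ester by two 1,2-hydride transfers to the allylic alcohol without changing the alkene geometry, the silyl ether or the benzyl ether.

**Step 6**
Reactants: 9 (E)-2-[4-(benzyloxy)-3-methoxybenzyl]-4-(tert-butyldimethylsilyloxy)but-2-en-1-ol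
Product: 10 {(2R,3R)-2-[4-(benzyloxy)-3-methoxybenzyl]-3-[(tert-butyldimethylsilyloxy)methyl]oxiran-2-yl}methanol
Conditions: Ti(OiPr)4 (10 mol %), D-(−)-DIPT (12 mol %), t-BuOOH (2 equiv, decane), 4 Å MS, CH2Cl2, −20 °C
Reagents that add atoms: tert-butyl hydroperoxide, CC(C)(C)OO
Why: Katsuki–Sharpless asymmetric epoxidation: 9 (through its C2–OH) and t-BuOOH displace isopropoxide on the titanium–tartrate dimer, and the titanium-activated peroxide oxygen is handed to the C3=C4 π bond in one concerted, suprafacial event that makes the C3–O3 and C4–O3 bonds together. The closest known reaction type is the catalytic (molecular-sieve) epoxidation of 2,3E-disubstituted primary allylic alcohols, the substrate class on which this reaction is most dependable. The one ring closed, the oxirane O3–C3–C4, arises by [2+1] oxygen-atom transfer to the alkene and not by displacement, so the E geometry of 9 is carried unchanged into the trans relation of CH2OH and CH2OTBS. The absolute configuration at both C3 and C4 is dictated by the tartrate: L-(+)-tartrates give the 2S series with such alcohols, so D-(−)-DIPT should give (2R,3R)-10, which has C3 as in the target and C4 with its C–O bond on the face from which it must later be expelled. The step needs enantiofacial selectivity, and the substrate secures it by offering titanium a single binding site (free C2–OH, O5 silylated, phenol benzylated) next to an alkene that has no substituent cis to the carbinol to clash with the ligand. Low temperature and the bulkier isopropyl tartrate should hold back alkoxide opening of the product.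

**Step 7**
Reactants: 11 3,4-dimethoxybenzyl chloride (veratryl chloride)
Product: 12 (3,4-dimethoxybenzyl)magnesium chloride (about 0.25 M in THF, titrated, used the same day)
Conditions: Mg turnings (excess), THF, 0 °C, slow addition at high dilution
Reagents that add atoms: magnesium, [Mg]
Why: Grignard formation by insertion of magnesium into a benzylic C–Cl bond is workable for alkoxy-substituted benzyl chlorides when the halide is kept cold and dilute over excess metal, so that insertion outruns coupling of the reagent with unreacted chloride.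

**Step 8**
Reactants: 10 {(2R,3R)-2-[4-(benzyloxy)-3-methoxybenzyl]-3-[(tert-butyldimethylsilyloxy)methyl]oxiran-2-yl}methanol; 12 (3,4-dimethoxybenzyl)magnesium chloride
Product: 13 (2S,3S)-2-[4-(benzyloxy)-3-methoxybenzyl]-3-[(tert-butyldimethylsilyloxy)methyl]-4-(3,4-dimethoxyphenyl)butane-1,2-diol
Conditions: 12 (4 equiv), CuI (20 mol %), THF, −30 → 0 °C; aq NH4Cl
Reagents that add atoms: none
Why: Copper-catalysed Grignard opening of a 2,3-epoxy alcohol at its distal carbon: after one equivalent of 12 has deprotonated the C2–OH, the benzylcopper species attacks C4 anti to the C4–O3 bond (SN2, inversion) because C3 is fully substituted, so C3–O3 is retained, C4 becomes S, and O3 and C7 end up cis in the later ring.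

**Step 9**
Reactants: 13 (2S,3S)-2-[4-(benzyloxy)-3-methoxybenzyl]-3-[(tert-butyldimethylsilyloxy)methyl]-4-(3,4-dimethoxyphenyl)butane-1,2-diol
Product: 14 (2S,3S)-2-[4-(benzyloxy)-3-methoxybenzyl]-3-[(tert-butyldimethylsilyloxy)methyl]-4-(3,4-dimethoxyphenyl)-2-hydroxybutanal
Conditions: IBX (1.5 equiv), DMSO, rt
Reagents that add atoms: none
Why: IBX oxidises the primary alcohol of a 1,2-diol to the α-hydroxy aldehyde without glycol cleavage, the tertiary O3–H cannot be oxidised, and neither C3 (quaternary) nor C4 (not α to the carbonyl) can epimerise.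

**Step 10**
Reactants: 14 (2S,3S)-2-[4-(benzyloxy)-3-methoxybenzyl]-3-[(tert-butyldimethylsilyloxy)methyl]-4-(3,4-dimethoxyphenyl)-2-hydroxybutanal
Product: 15 (2S,3S)-2-[4-(benzyloxy)-3-methoxybenzyl]-3-[(tert-butyldimethylsilyloxy)methyl]-4-(3,4-dimethoxyphenyl)-2-hydroxybutanoic acid
Conditions: NaClO2, NaH2PO4, 2-methyl-2-butene (large excess), t-BuOH–H2O, 0 °C → rt
Reagents that add atoms: sodium chlorite, [Na+].[O-]Cl=O
Why: The Pinnick oxidation converts the hindered α-hydroxy aldehyde into the acid under buffered conditions, and the excess alkene intercepts hypochlorous acid before it can chlorinate the electron-rich rings.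

**Step 11**
Reactants: 15 (2S,3S)-2-[4-(benzyloxy)-3-methoxybenzyl]-3-[(tert-butyldimethylsilyloxy)methyl]-4-(3,4-dimethoxyphenyl)-2-hydroxybutanoic acid
Product: 17 O-benzyltrachelogenin [(3S,4S)-3-[4-(benzyloxy)-3-methoxybenzyl]-4-(3,4-dimethoxybenzyl)-3-hydroxyoxolan-2-one], via seco hydroxy acid 16 (not isolated)
Conditions: 1 M HCl, THF, rt
Reagents that add atoms: none
Why: Acid hydrolysis of the primary silyl ether frees O5–H, which closes the five-membered ring on the C2 acid by acid-catalysed 5-exo-trig lactonisation without touching either stereocentre, since the adjacent carbonyl disfavours ionisation of the tertiary carbinol.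

**Step 12**
Reactants: 17 O-benzyltrachelogenin
Product: 18 trachelogenin [(3S,4S)-4-(3,4-dimethoxybenzyl)-3-hydroxy-3-(4-hydroxy-3-methoxybenzyl)oxolan-2-one]
Conditions: H2 (1 atm), 10 % Pd/C, EtOAc–EtOH, rt
Reagents that add atoms: none
Why: Catalytic hydrogenolysis cleaves only the benzylic C–O bond of the aryl benzyl ether, because the molecule has no other benzylic heteroatom bond and the lactone, O3–H and methyl ethers are inert.

**Compound list**
1 | 4-(benzyloxy)-3-methoxybenzaldehyde | COc1cc(C=O)ccc1OCc1ccccc1 | starting material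
2 | [4-(benzyloxy)-3-methoxyphenyl]methanol | COc1cc(CO)ccc1OCc1ccccc1 | intermediate
3 | 4-(benzyloxy)-3-methoxybenzyl bromide | COc1cc(CBr)ccc1OCc1ccccc1 | intermediate
4 | ethyl (triphenyl-λ5-phosphanylidene)acetate | CCOC(=O)C=P(c1ccccc1)(c1ccccc1)c1ccccc1 | starting material
5 | {3-[4-(benzyloxy)-3-methoxyphenyl]-1-ethoxy-1-oxopropan-2-yl}triphenylphosphonium bromide (racemic) | CCOC(=O)C(Cc1ccc(OCc2ccccc2)c(OC)c1)[P+](c1ccccc1)(c1ccccc1)c1ccccc1.[Br-] | intermediate
6 | ethyl 3-[4-(benzyloxy)-3-methoxyphenyl]-2-(triphenyl-λ5-phosphanylidene)propanoate | CCOC(=O)C(Cc1ccc(OCc2ccccc2)c(OC)c1)=P(c1ccccc1)(c1ccccc1)c1ccccc1 | intermediate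
7 | (tert-butyldimethylsilyloxy)acetaldehyde | CC(C)(C)[Si](C)(C)OCC=O | starting material
8 | ethyl (E)-2-[4-(benzyloxy)-3-methoxybenzyl]-4-(tert-butyldimethylsilyloxy)but-2-enoate | CCOC(=O)/C(Cc1ccc(OCc2ccccc2)c(OC)c1)=C/CO[Si](C)(C)C(C)(C)C | intermediate
9 | (E)-2-[4-(benzyloxy)-3-methoxybenzyl]-4-(tert-butyldimethylsilyloxy)but-2-en-1-ol | OC/C(Cc1ccc(OCc2ccccc2)c(OC)c1)=C/CO[Si](C)(C)C(C)(C)C | intermediate
10 | {(2R,3R)-2-[4-(benzyloxy)-3-methoxybenzyl]-3-[(tert-butyldimethylsilyloxy)methyl]oxiran-2-yl}methanol | OC[C@@]1(Cc2ccc(OCc3ccccc3)c(OC)c2)O[C@@H]1CO[Si](C)(C)C(C)(C)C | intermediate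
11 | 3,4-dimethoxybenzyl chloride | COc1ccc(CCl)cc1OC | starting material
12 | (3,4-dimethoxybenzyl)magnesium chloride | COc1ccc(C[Mg]Cl)cc1OC | intermediate
13 | (2S,3S)-2-[4-(benzyloxy)-3-methoxybenzyl]-3-[(tert-butyldimethylsilyloxy)methyl]-4-(3,4-dimethoxyphenyl)butane-1,2-diol | OC[C@](O)(Cc1ccc(OCc2ccccc2)c(OC)c1)[C@H](CO[Si](C)(C)C(C)(C)C)Cc1ccc(OC)c(OC)c1 | intermediate
14 | (2S,3S)-2-[4-(benzyloxy)-3-methoxybenzyl]-3-[(tert-butyldimethylsilyloxy)methyl]-4-(3,4-dimethoxyphenyl)-2-hydroxybutanal | O=C[C@](O)(Cc1ccc(OCc2ccccc2)c(OC)c1)[C@H](CO[Si](C)(C)C(C)(C)C)Cc1ccc(OC)c(OC)c1 | intermediate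
15 | (2S,3S)-2-[4-(benzyloxy)-3-methoxybenzyl]-3-[(tert-butyldimethylsilyloxy)methyl]-4-(3,4-dimethoxyphenyl)-2-hydroxybutanoic acid | OC(=O)[C@](O)(Cc1ccc(OCc2ccccc2)c(OC)c1)[C@H](CO[Si](C)(C)C(C)(C)C)Cc1ccc(OC)c(OC)c1 | intermediate
16 | (2S,3S)-2-[4-(benzyloxy)-3-methoxybenzyl]-4-(3,4-dimethoxyphenyl)-2-hydroxy-3-(hydroxymethyl)butanoic acid | OC(=O)[C@](O)(Cc1ccc(OCc2ccccc2)c(OC)c1)[C@H](CO)Cc1ccc(OC)c(OC)c1 | intermediate
17 | (3S,4S)-3-[4-(benzyloxy)-3-methoxybenzyl]-4-(3,4-dimethoxybenzyl)-3-hydroxyoxolan-2-one | COc1cc(C[C@@]2(O)C(=O)OC[C@@H]2Cc2ccc(OC)c(OC)c2)ccc1OCc1ccccc1 | intermediate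
18 | trachelogenin, (3S,4S)-4-(3,4-dimethoxybenzyl)-3-hydroxy-3-(4-hydroxy-3-methoxybenzyl)oxolan-2-one | COc1cc(C[C@@]2(O)C(=O)OC[C@@H]2Cc2ccc(OC)c(OC)c2)ccc1O | target

**Step count**
Total steps: 12. Longest linear sequence: 11 (steps 1–6 and 8–12, from 1). Step 7 is a one-step branch from 11.

**Steps most likely to fail**

1. Step 8.
   - What may go wrong: the free C2 alkoxide can start a Payne migration of the oxirane toward C2, followed by attack at the unhindered terminus.
   - What may go wrong: SN2 attack at C4 is crowded by quaternary C3 and the silyloxymethyl arm. A slow reaction leaves time for chloride-mediated or Lewis-acid-induced opening and for silyl migration from O5 to O2.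
   - Fallback, from 10: the C2 hydroxyl is capped (Et3SiCl, imidazole, CH2Cl2, 0 °C) to give the triethylsilyl ether of the epoxy alcohol F1, which has no alkoxide to start the migration.
   - F1 is opened at C4 with a stoichiometric magnesium cuprate made from 12 and CuBr·SMe2 (THF–Me2S, −30 → 0 °C) to give the bis-silylated tertiary alcohol F2.
   - The primary triethylsilyl ether is then removed in preference to the tert-butyldimethylsilyl ether (PPTS, MeOH, 0 °C), which returns the route to 13.

2. Step 7.
   - What may go wrong: Wurtz-type reductive dimerisation and self-alkylation of the very reactive, electron-rich benzylic chloride during insertion would lower the titre of the reagent.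
   - Fallback, from 11: the carbanion is generated without halide present. Displacement of chloride by tributylstannyllithium (Bu3SnH, LDA, THF, −78 °C) gives the storable (3,4-dimethoxybenzyl)tributylstannane F3.
   - Tin–lithium exchange (n-BuLi, THF, −78 °C) gives 3,4-dimethoxybenzyllithium F4 with no alkyl halide in the flask.
   - Anhydrous MgCl2 converts F4 into 12, where the route is rejoined.

3. Step 6.
   - What may go wrong: crowding of titanium by the 2-benzyl group could erode enantiofacial selectivity or stall turnover, and titanium could assist alkoxide opening of the product.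
   - Fallback, from 9: the hydroxyl-directed metal peroxide is replaced by an undirected chiral dioxirane (Shi epoxidation: D-fructose-derived ketone, Oxone, K2CO3 buffer at about pH 10.5, MeCN–dimethoxymethane–H2O, 0 °C).
   - The spiro transition state reads the E-trisubstituted alkene itself. It is predicted to give the same (2R,3R) sense that it gives with E-cinnamyl-type alcohols.
   - The route is rejoined directly at 10, and no compound outside the list is made (F0).

**Further compounds**
F1 | step 8 | tert-butyl({(2R,3R)-3-[4-(benzyloxy)-3-methoxybenzyl]-3-[(triethylsilyloxy)methyl]oxiran-2-yl}methoxy)dimethylsilane | CC[Si](CC)(CC)OC[C@@]1(Cc2ccc(OCc3ccccc3)c(OC)c2)O[C@@H]1CO[Si](C)(C)C(C)(C)C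
F2 | step 8 | (2S,3S)-2-[4-(benzyloxy)-3-methoxybenzyl]-3-[(tert-butyldimethylsilyloxy)methyl]-4-(3,4-dimethoxyphenyl)-1-(triethylsilyloxy)butan-2-ol | CC[Si](CC)(CC)OC[C@](O)(Cc1ccc(OCc2ccccc2)c(OC)c1)[C@H](CO[Si](C)(C)C(C)(C)C)Cc1ccc(OC)c(OC)c1
F3 | step 7 | (3,4-dimethoxybenzyl)tributylstannane | CCCC[Sn](CCCC)(CCCC)Cc1ccc(OC)c(OC)c1
F4 | step 7 | 3,4-dimethoxybenzyllithium | [Li]Cc1ccc(OC)c(OC)c1
F0 | step 6 | none | none
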